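With the quinone ring numbered C1(=O), C2(OH), C3(henicosyl), C4(=O), C5(OMe), C6(H), everything rests on cutting the C1–C6 bond. The key step makes it by thermal ring expansion of a squarate-derived 4-(1-methoxyvinyl)-4-silyloxycyclobutenone: electrocyclic opening gives a dienylketene whose ketene carbon (C1) and enol-ether CH2 terminus (C6) close the six-membered ring by 6π electrocyclisation; tautomerisation and oxidation give the quinone. The step exploits the para-dioxygenated ring with its C5(OMe)=C6H enol-ether edge: the four-membered precursor carries C2–O, C3–alkyl and C4–O, so all six ring carbons, four oxygens and the chain are set regiospecifically in one operation.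

Key step: step 3

Remark: the target has no stereocentre; the cyclobutenone intermediates are racemic and their stereocentres vanish in step 3. Di-tert-butyl squarate and 1-bromohenicosane are taken as purchasable.

Step 1
Reactants: 1 di-tert-butyl squarate (3,4-di-tert-butoxycyclobut-3-ene-1,2-dione); 2 methyl vinyl ether (methoxyethene)
Product: 5 2,3-di-tert-butoxy-4-(1-methoxyethenyl)-4-(trimethylsilyloxy)cyclobut-2-en-1-one (racemic), via 1-methoxyvinyllithium 3 (not isolated), via lithium alkoxide adduct 4 (not isolated)
Conditions: 2, t-BuLi, THF, −78 to 0 °C; then 1, −78 °C; then Me3SiCl, −78 °C to rt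
Reagents that add atoms: chlorotrimethylsilane, C[Si](C)(C)Cl
Why: Deprotonated methyl vinyl ether should add once, in 1,2-fashion, to one of the two equivalent carbonyls of the squarate ester at −78 °C (organolithium carbonyl addition; the remaining carbonyl is a deactivated vinylogous ester), and the tertiary lithium alkoxide is capped in the same flask as its trimethylsilyl ether; the new quaternary centre is racemic and is erased in step 3.

Step 2
Reactants: 5 2,3-di-tert-butoxy-4-(1-methoxyethenyl)-4-(trimethylsilyloxy)cyclobut-2-en-1-one; 6 1-bromohenicosane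
Product: 10 2-tert-butoxy-3-henicosyl-4-(1-methoxyethenyl)-4-(trimethylsilyloxy)cyclobut-2-en-1-one (racemic), via henicosylmagnesium bromide 7 (not isolated), via bromomagnesium alkoxide adduct 8 (not isolated), via tertiary trifluoroacetate 9 (not isolated)
Conditions: 6, Mg, THF, 50 °C; then 5, THF, −78 to 0 °C; then (CF3CO)2O, −78 °C; aq NaHCO3
Reagents that add atoms: none
Why: The Grignard reagent should add to the remaining carbonyl, and trifluoroacetylation of the new tertiary alkoxide triggers ionisation to an allyl cation that is stabilised by the distal tert-butoxy oxygen and collapses with loss of isobutene (1,2-addition followed by a Stork–Danheiser-type 1,3-carbonyl transposition, the standard way to exchange one alkoxy group of a squarate adduct for carbon), which places the chain next to the carbinol carbon and the surviving tert-butoxy group next to the new carbonyl; direct addition–elimination at the alkoxy-bearing β-carbon would lead to the same product.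

Step 3
Reactants: 10 2-tert-butoxy-3-henicosyl-4-(1-methoxyethenyl)-4-(trimethylsilyloxy)cyclobut-2-en-1-one
Product: 14 2-tert-butoxy-3-henicosyl-5-methoxycyclohexa-2,5-diene-1,4-dione, via dienylketene 11 (not isolated), via cyclohexadienone 12 (not isolated), via hydroquinone mono-silyl ether 13 (not isolated)
Conditions: toluene, 110 °C; then (NH4)2Ce(NO3)6, MeCN–H2O, 0 °C
Reagents that add atoms: none
Why: Heating should open the cyclobutenone by a conrotatory 4π electrocyclic ring opening in which the silyloxy donor rotates outward (torquoselectivity), so that dienylketene 11 forms with the 1-methoxyvinyl group cis to the ketene. The electrophilic ketene carbon (future C1) and the nucleophilic enol-ether CH2 terminus (future C6) then join in a thermal disrotatory 6π electrocyclisation, which closes the six-membered carbocycle and gives dienone 12; its C6 hydrogen shifts to oxygen to give the aromatic hydroquinone mono-silyl ether 13. The closest known reaction type is the thermal ring expansion of 4-alkenyl-4-hydroxy (or silyloxy) cyclobutenones to hydroquinones and quinones (Moore rearrangement). No stereocentre is formed, and the racemic C4 centre of 10 disappears. The only selectivity needed is regiochemical and is built into 10: alkoxy on the ketene α-carbon (C2), the chain on C3, oxygen on C4 and methoxy on C5, with outward rotation of the silyloxy group securing the geometry that can cyclise. Oxidation with (NH4)2Ce(NO3)6 should then convert 13 into the quinone, silicon leaving as silanol while both ring oxygens are retained; any early loss of the tert-butyl group here only anticipates step 4.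

Step 4
Reactants: 14 2-tert-butoxy-3-henicosyl-5-methoxycyclohexa-2,5-diene-1,4-dione
Product: 15 3-henicosyl-2-hydroxy-5-methoxycyclohexa-2,5-diene-1,4-dione
Conditions: CF3CO2H, CH2Cl2, 0 °C to rt
Reagents that add atoms: none
Why: Anhydrous acid should ionise only the tert-butyl vinylogous ester (acidolysis by loss of the tert-butyl cation as isobutene), while the methyl vinylogous ester cannot fragment in this way and stays, which unveils the C2 hydroxyl of the target.

Compound list
1 | di-tert-butyl squarate (3,4-di-tert-butoxycyclobut-3-ene-1,2-dione) | CC(C)(C)OC1=C(OC(C)(C)C)C(=O)C1=O | starting material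
2 | methyl vinyl ether (methoxyethene) | COC=C | starting material
3 | 1-methoxyvinyllithium | [Li]C(=C)OC | intermediate
4 | lithium 2,3-di-tert-butoxy-1-(1-methoxyethenyl)-4-oxocyclobut-2-en-1-olate (racemic) | [Li]OC1(C(=C)OC)C(=O)C(OC(C)(C)C)=C1OC(C)(C)C | intermediate
5 | 2,3-di-tert-butoxy-4-(1-methoxyethenyl)-4-(trimethylsilyloxy)cyclobut-2-en-1-one (racemic) | C=C(OC)C1(O[Si](C)(C)C)C(=O)C(OC(C)(C)C)=C1OC(C)(C)C | intermediate
6 | 1-bromohenicosane | CCCCCCCCCCCCCCCCCCCCCBr | starting material
7 | henicosylmagnesium bromide | CCCCCCCCCCCCCCCCCCCCC[Mg]Br | intermediate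
8 | bromomagnesium 2,3-di-tert-butoxy-1-henicosyl-4-(1-methoxyethenyl)-4-(trimethylsilyloxy)cyclobut-2-en-1-olate (mixture of racemic diastereomers) | C=C(OC)C1(O[Si](C)(C)C)C(O[Mg]Br)(CCCCCCCCCCCCCCCCCCCCC)C(OC(C)(C)C)=C1OC(C)(C)C | intermediate
9 | 2,3-di-tert-butoxy-1-henicosyl-4-(1-methoxyethenyl)-4-(trimethylsilyloxy)cyclobut-2-en-1-yl trifluoroacetate (mixture of racemic diastereomers) | C=C(OC)C1(O[Si](C)(C)C)C(OC(=O)C(F)(F)F)(CCCCCCCCCCCCCCCCCCCCC)C(OC(C)(C)C)=C1OC(C)(C)C | intermediate
10 | 2-tert-butoxy-3-henicosyl-4-(1-methoxyethenyl)-4-(trimethylsilyloxy)cyclobut-2-en-1-one (racemic) | C=C(OC)C1(O[Si](C)(C)C)C(=O)C(OC(C)(C)C)=C1CCCCCCCCCCCCCCCCCCCCC | intermediate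
11 | (3E)-2-tert-butoxy-3-henicosyl-5-methoxy-4-(trimethylsilyloxy)hexa-1,3,5-trien-1-one (dienylketene) | O=C=C(OC(C)(C)C)/C(CCCCCCCCCCCCCCCCCCCCC)=C(/O[Si](C)(C)C)C(OC)=C | intermediate
12 | 2-tert-butoxy-3-henicosyl-5-methoxy-4-(trimethylsilyloxy)cyclohexa-2,4-dien-1-one | O=C1CC(OC)=C(O[Si](C)(C)C)C(CCCCCCCCCCCCCCCCCCCCC)=C1OC(C)(C)C | intermediate
13 | 2-tert-butoxy-3-henicosyl-5-methoxy-4-(trimethylsilyloxy)phenol | Oc1cc(OC)c(O[Si](C)(C)C)c(CCCCCCCCCCCCCCCCCCCCC)c1OC(C)(C)C | intermediate
14 | 2-tert-butoxy-3-henicosyl-5-methoxycyclohexa-2,5-diene-1,4-dione | COC1=CC(=O)C(OC(C)(C)C)=C(CCCCCCCCCCCCCCCCCCCCC)C1=O | intermediate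
15 | 3-henicosyl-2-hydroxy-5-methoxycyclohexa-2,5-diene-1,4-dione | CCCCCCCCCCCCCCCCCCCCCC1=C(O)C(=O)C=C(OC)C1=O | target

Total step count: 4. Longest linear sequence: 4 steps (1 → 5 → 10 → 14 → 15).

Steps most likely to fail, in order of risk: step 2, step 3, step 4. Step 1 combines only standard operations.

Step 2. The acid-labile 1-methoxyvinyl enol ether may be protonated or trifluoroacetylated while the tertiary trifluoroacetate ionises, or the Grignard reagent may add sluggishly to the hindered vinylogous ester carbonyl. The fallback runs the cationic transposition before any enol ether is present and uses the other regiochemical mode of the same ring expansion. It sets out from 1 and comes back at 14. Addition of 7 to 1 and quenching with (CF3CO)2O should give 3-tert-butoxy-4-henicosylcyclobut-3-ene-1,2-dione F1. Separately, 2 is brominated to 1,2-dibromo-1-methoxyethane F2, which is dehydrobrominated with Et3N to (Z)-1-bromo-2-methoxyethene F3, and bromine–lithium exchange with t-BuLi then gives (Z)-2-methoxyvinyllithium F4. F4 should add to the more electrophilic carbonyl of F1, the one next to the alkoxy-bearing carbon, to give racemic 3-tert-butoxy-2-henicosyl-4-hydroxy-4-[(Z)-2-methoxyethenyl]cyclobut-2-en-1-one F5. Thermolysis of F5 in toluene should give 3-tert-butoxy-2-henicosyl-6-methoxybenzene-1,4-diol F6, and oxidation of F6 with Ag2O returns to 14. In this variant the ring closes between the other carbonyl carbon and the methoxy-bearing carbon.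

Step 3. The thermal cascade may be diverted by premature loss of isobutene from the tert-butoxy group, by desilylation, or by trapping or dimerisation of the ketene before it cyclises. The fallback takes the ring ready-made from an arene and only adjusts its oxidation level, so it no longer builds the ring. It sets out from 6 and comes back at 15. Commercial 1,2,4,5-tetramethoxybenzene is lithiated with n-BuLi to 2,3,5,6-tetramethoxyphenyllithium F7, which is alkylated with 6 to 3-henicosyl-1,2,4,5-tetramethoxybenzene F8. Oxidative demethylation of F8 with (NH4)2Ce(NO3)6 should give 3-henicosyl-2,5-dimethoxycyclohexa-2,5-diene-1,4-dione F9. Acid hydrolysis of F9 with HClO4, expected to favour the methoxy group flanked by the chain, then gives 15.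

Step 4. The acidolysis may not stop cleanly at the tert-butyl group: the C5 methoxy group may be exchanged or hydrolysed, or the tert-butyl cation may be recaptured. The fallback removes both alkyl groups and puts the methyl group back selectively. It sets out from 14 and comes back at 15. Saponification of both vinylogous esters of 14 with aqueous NaOH, followed by acidification, should give 3-henicosyl-2,5-dihydroxycyclohexa-2,5-diene-1,4-dione F10. Acid-catalysed methanolysis of F10 (MeOH, catalytic H2SO4) should then esterify the unhindered C5 hydroxyl next to C6–H in preference to the C2 hydroxyl next to the chain, giving 15.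

Further compounds
F1 | step 2 | 3-tert-butoxy-4-henicosylcyclobut-3-ene-1,2-dione | CC(C)(C)OC1=C(CCCCCCCCCCCCCCCCCCCCC)C(=O)C1=O
F2 | step 2 | 1,2-dibromo-1-methoxyethane | COC(Br)CBr
F3 | step 2 | (Z)-1-bromo-2-methoxyethene | CO/C=C\Br
F4 | step 2 | (Z)-2-methoxyvinyllithium | CO/C=C\[Li]
F5 | step 2 | 3-tert-butoxy-2-henicosyl-4-hydroxy-4-[(Z)-2-methoxyethenyl]cyclobut-2-en-1-one (racemic) | CO/C=C\C1(O)C(=O)C(CCCCCCCCCCCCCCCCCCCCC)=C1OC(C)(C)C
F6 | step 2 | 3-tert-butoxy-2-henicosyl-6-methoxybenzene-1,4-diol | COc1cc(O)c(OC(C)(C)C)c(CCCCCCCCCCCCCCCCCCCCC)c1O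
F7 | step 3 | 2,3,5,6-tetramethoxyphenyllithium | [Li]c1c(OC)c(OC)cc(OC)c1OC
F8 | step 3 | 3-henicosyl-1,2,4,5-tetramethoxybenzene | CCCCCCCCCCCCCCCCCCCCCc1c(OC)c(OC)cc(OC)c1OC
F9 | step 3 | 3-henicosyl-2,5-dimethoxycyclohexa-2,5-diene-1,4-dione | CCCCCCCCCCCCCCCCCCCCCC1=C(OC)C(=O)C=C(OC)C1=O
F10 | step 4 | 3-henicosyl-2,5-dihydroxycyclohexa-2,5-diene-1,4-dione | CCCCCCCCCCCCCCCCCCCCCC1=C(O)C(=O)C=C(O)C1=O
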